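## Analysis of the target

Target 23 is a (2S)-flavan (benzo ring A, dihydropyran ring C, phenyl ring B) that carries at C8 a benzofuran-2-yl group (furan part O1', C2', C3'; benzo part C3a' to C7a'). Ring A has a methoxyl at C5 and a free hydroxyl at C7; the benzofuran has a methoxyl at C4', a methyl at C5' and a free hydroxyl at C6'. The only stereocentre is C2 (S), a benzylic carbon bound to O1. It has no partner to relay from, so its configuration must come from a reagent or catalyst, and it can be lost by acid ionisation or by hydrogenolysis of the C2–O1 bond. The C8–C2' bond is flanked by O1 and the C7 oxygen and is crowded, but rotation about it is fast because one partner is a five-membered ring, so it is not a stereo element. Sensitive groups are the two free phenols on very electron-rich rings, the C2–O1 benzylic ether and the C2'=C3' bond of the benzofuran. The difficulty lies in telling four oxygens on two rings apart (two methylated, two free) and in the contiguous oxygen, methyl, oxygen pattern at C4', C5', C6', which is awkward to set by aromatic substitution. The strategy rests on the benzo ring of the benzofuran: C4' (O), C5' (Me), C6' (O) and C7' (H) are the carbonyl carbon, C2, C3 and C4 of a 2-methyl-3-alkoxycyclobutenone, fused across the C3a'–C7a' edge of a furan that already carries the flavan.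

## Retrosynthetic reasoning

**End game.** The two free phenols of 23 are carried as benzyl ethers and released together from 22 by hydrogenolysis, so only one kind of protecting group is used. Ether 22 comes from phenol 21 by O-methylation; 21 has a single free hydroxyl, at C4', so no selectivity question arises.

**Benzo ring of the benzofuran (key disconnection).** In 21 the bonds C7'–C7a' and C3a'–C4' are cut, which leads to furylstannane 12 and the racemic 4-chlorocyclobutenone 18. Cutting here, and not at C8–C2' or inside the furan ring, means the fully substituted benzene is never made by aromatic substitution. The hydroxyl at C4', the methyl at C5' and the benzyloxy group at C6' are the carbonyl, C2 and C3 of 18. Forward, a Stille coupling must join C4 of 18 to the tin-bearing furan carbon. The coupled cyclobutenone 19 must then open to dienylketene 20 and close onto the neighbouring furan β-carbon.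

**Cyclobutenone 18.** The C–Cl bond is traced to the carbinol of 17. Alcohol 17 is the product of hydride addition to dione 16 at the carbonyl next to the benzyloxy-bearing carbon; this is the step that fixes which carbon ends as C4' and which as C7'. Dione 16 follows from dibenzyl squarate 14 by addition of one methyl nucleophile and acid-induced loss of one benzyloxy group, and 14 from squaric acid 13.

**Stannane 12.** The C–Sn bond is made by deprotonation of the only free furan α-position of arylfuran 10. The C8–C2' bond of 10 is cut to give bromide 8 and furan-2-ylboronic acid 9, and 8 comes from flavan 7 by electrophilic bromination. An acetyl group at C8, turned into the furan by allylation, oxidative cleavage and cyclodehydration, was considered as an alternative handle. It was set aside for two reasons. No dependable way was seen to close the C4–C4a bond of a chroman that carries an aryl ketone: halogen–metal exchange is excluded by the ketone, and Friedel–Crafts alkylation by the ionisable benzylic ether. It would also spend three steps, one of them acidic on an electron-rich furan, where one cross-coupling suffices.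

**Flavan 7.** Ring C is cut at O1–C2 and not at C4–C4a, because closure at oxygen by SN2 on a carbinol of known configuration is stereospecific. Mitsunobu inversion of the (R)-alcohol 6 gives (2S). The stereocentre of 6 is set by catalytic asymmetric reduction of ketone 5. Ketone 5 comes from chalcone 4 by saturation of the C3=C4 bond, and 4 from aldehyde 2 and acetophenone 3 by aldol condensation (C3–C4 bond). Aldehyde 2 is the 4-O-benzyl ether of 1. The substitution of 1 fixes ring A without any regiochemical step: the formyl carbon becomes C4, the chelated hydroxyl becomes O1, the para hydroxyl becomes the C7 oxygen and the methoxyl is that of C5.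

## Alternatives that were turned down

**Alternative 1:** Ring A is taken apart by a Danheiser benzannulation into diazo ketone A2 and siloxyalkyne A3. Irradiation of A2 would give a vinylketene by Wolff rearrangement (C5–C6). Its [2+2] addition to A3, 4π opening and 6π closure would form C8–C8a, C6–C7 and C4a–C8a and give phenol A1; ring C would then be closed by Mitsunobu inversion.
- For it: ring A is made with every substituent in place in one operation, and the crowded C8–C2' bond is present from the start. On this point it is stronger than the chosen route, which depends on the site selectivity of a bromination (step 6) and on a hindered cross-coupling (step 7).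
- Against it: A3 already contains the complete 4'-methoxy-5'-methyl-6'-oxy benzofuran, so the hardest pattern of the target is only moved into a starting material that needs its own long synthesis. A2 is a light- and acid-sensitive diazo ketone that also carries the stereocentre. The alkynylbenzofuran chromophore of A3 absorbs where A2 must be excited. Two kinds of silyl ether must be removed in order, and three steps follow the key step against two here.
- Comparison: the chosen strategy builds that benzofuran pattern by construction from a four-carbon unit and leaves only two steps after the key step.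

**Alternative 2:** Ring C is cut at O1–C2 and C3–C4. The Lewis acid Sc(OTf)3 A7, paired with a chiral pybox ligand, would ionise salicyl alcohol A5 to an ortho-quinone methide, which adds styrene A6 in a hetero-Diels–Alder reaction to give the 8-acetylflavan A4 with C2 set.
- For it: ring, two bonds and the stereocentre come in one step from simple materials. In step economy for the flavan it is clearly stronger than the four steps (2 to 5) used here.
- Against it: A5 has a second hydroxyl para to the benzylic carbon, so a para-quinone methide is an equally easy and unproductive ionisation. The acetyl group and both phenols chelate A7 and compete with the chiral ligand. A simple styrene adds through an open benzylic cation far from the metal, so facial control at C2 is weakly founded. A4 also leaves the benzofuran unsolved: the acetyl group must still be turned into a furan before a benzannulation.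
- Comparison: the chosen route sets C2 by a well-behaved catalytic ketone reduction followed by a stereospecific inversion, so its risk sits in one step and not in the stereocentre.

**Alternative 3:** The furan ring of the benzofuran is cut at C2'=C3'. Base would convert phosphonium salt A9 into an ylide that attacks the neighbouring aryl ester carbonyl in an intramolecular Wittig reaction, giving benzofuran A8.
- For it: this is a mild, convergent and dependable way to 2-arylbenzofurans, without tin or a strained ring. In the reliability of the ring-forming event it is at least as strong as the chosen key step.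
- Against it: the C4', C5', C6' pattern is not created but must already be present in the phenol half of A9, a pentasubstituted benzene whose regiocontrolled synthesis is exactly the difficulty of the target. The ester carbonyl is flanked by two ortho oxygens and is electron-rich, which slows both its formation and the ylide attack. A silyl and a benzyl ether mean two deprotections.
- Comparison: the chosen strategy offers the substitution pattern by construction from 18 and a single final deprotection.

Key step: step 13

Remark: aldehyde 1, acetophenone 3, boronic acid 9 and squaric acid 13 are taken as purchasable. Chloride 18 is used as the racemate, because its C4 centre ends as the aromatic C7' carbon. Furan carbons in 10 to 12, 19 and 20 are named by the benzofuran positions they become.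

## Route

Step 1
Reactants: 1 2,4-dihydroxy-6-methoxybenzaldehyde
Product: 2 4-(benzyloxy)-2-hydroxy-6-methoxybenzaldehyde
Conditions: BnBr, NaHCO3, KI (cat.), MeCN, 60 °C
Reagents that add atoms: benzyl bromide BrCc1ccccc1
Why: Williamson etherification; the 4-hydroxyl (para to the formyl group, not hydrogen-bonded) is the more acidic and accessible phenol, while the 2-hydroxyl is held in a chelate with the aldehyde, so a weak base should alkylate O4 only.

Step 2
Reactants: 2 4-(benzyloxy)-2-hydroxy-6-methoxybenzaldehyde; 3 acetophenone
Product: 4 (E)-3-[4-(benzyloxy)-2-hydroxy-6-methoxyphenyl]-1-phenylprop-2-en-1-one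
Conditions: KOH (aq.), EtOH, rt, dark; AcOH work-up
Reagents that add atoms: none
Why: Claisen–Schmidt condensation; the aldehyde has no α-hydrogen, the ketone enolate adds and E1cB dehydration gives the conjugated E-enone, and the benzyl ether is inert to hydroxide.

Step 3
Reactants: 4 (E)-3-[4-(benzyloxy)-2-hydroxy-6-methoxyphenyl]-1-phenylprop-2-en-1-one
Product: 5 3-[4-(benzyloxy)-2-hydroxy-6-methoxyphenyl]-1-phenylpropan-1-one
Conditions: H2 (1 atm), RhCl(PPh3)3 (cat.), toluene/EtOH, 40 °C
Reagents that add atoms: none
Why: Homogeneous hydrogenation with RhCl(PPh3)3 saturates the enone C=C and leaves the aryl ketone, the benzyl ether and the arenes alone; 5 may sit partly as its cyclic hemiketal, which stays in equilibrium with the open ketone.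

Step 4
Reactants: 5 3-[4-(benzyloxy)-2-hydroxy-6-methoxyphenyl]-1-phenylpropan-1-one
Product: 6 5-(benzyloxy)-2-[(3R)-3-hydroxy-3-phenylpropyl]-3-methoxyphenol
Conditions: RuCl(p-cymene)[(R,R)-TsDPEN] (cat.), HCO2H/Et3N (5:2), EtOAc, 35 °C
Reagents that add atoms: none
Why: Noyori asymmetric transfer hydrogenation of an aryl alkyl ketone; the (R,R)-configured Ru–H/N–H catalyst delivers hydride to the face that gives the (R)-carbinol (phenyl versus CH2 discrimination through the CH–π contact with the arene ligand), and the phenol and benzyl ether are tolerated.

Step 5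
Reactants: 6 5-(benzyloxy)-2-[(3R)-3-hydroxy-3-phenylpropyl]-3-methoxyphenol
Product: 7 (2S)-7-(benzyloxy)-5-methoxy-2-phenylchroman
Conditions: PPh3, DIAD, THF, 0 °C to rt
Reagents that add atoms: none
Why: Intramolecular Mitsunobu etherification; the phenol, the only acidic hydroxyl, displaces the oxyphosphonium of the secondary benzylic alcohol in a 6-exo-tet SN2 closure with inversion, which turns the (R)-carbinol into (2S)-C2 without any acid that could ionise the benzylic centre.

Step 6
Reactants: 7 (2S)-7-(benzyloxy)-5-methoxy-2-phenylchroman
Product: 8 (2S)-7-(benzyloxy)-8-bromo-5-methoxy-2-phenylchroman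
Conditions: NBS (1.0 equiv), CH2Cl2, −78 to −20 °C
Reagents that add atoms: N-bromosuccinimide O=C1CCC(=O)N1Br
Why: Electrophilic aromatic bromination; C6 and C8 are each activated by three oxygens, but C8 lies next to the ring oxygen O1, whose lone pair is held in conjugation and which carries no freely rotating alkyl group, so C8 should be the more nucleophilic and less shielded site, as is usual for 5,7-dialkoxyflavans.

Step 7
Reactants: 8 (2S)-7-(benzyloxy)-8-bromo-5-methoxy-2-phenylchroman; 9 furan-2-ylboronic acid
Product: 10 2-[(2S)-7-(benzyloxy)-5-methoxy-2-phenylchroman-8-yl]furan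
Conditions: Pd(OAc)2 (cat.), SPhos, K3PO4, n-BuOH/H2O, 80 °C
Reagents that add atoms: none
Why: Suzuki–Miyaura coupling forming C8–C2'; the bulky, electron-rich biarylphosphine lets zerovalent palladium insert into the hindered, electron-rich C8–Br bond and speeds reductive elimination, and an excess of 9 offsets protodeboronation.

Step 8
Reactants: 10 2-[(2S)-7-(benzyloxy)-5-methoxy-2-phenylchroman-8-yl]furan
Product: 12 tributyl{5-[(2S)-7-(benzyloxy)-5-methoxy-2-phenylchroman-8-yl]furan-2-yl}stannane, via furyllithium 11 (not isolated)
Conditions: n-BuLi, THF, −78 to −30 °C; Bu3SnCl, −78 °C to rt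
Reagents that add atoms: n-butyllithium [Li]CCCC (lithium of 11); tributyltin chloride CCCC[Sn](Cl)(CCCC)CCCC
Why: α-Lithiation of a furan followed by trapping with the tin chloride; the one free furan α-C–H is the most acidic proton, and at low temperature the benzylic CH2 of the benzyl ether and the arene C6–H should be removed much more slowly.

Step 9
Reactants: 13 squaric acid (3,4-dihydroxycyclobut-3-ene-1,2-dione)
Product: 14 dibenzyl squarate (3,4-bis(benzyloxy)cyclobut-3-ene-1,2-dione)
Conditions: BnOH, toluene, reflux, Dean–Stark trap
Reagents that add atoms: benzyl alcohol OCc1ccccc1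
Why: Azeotropic esterification of a vinylogous diacid; squaric acid is strong enough to catalyse its own esterification, and removal of water drives both hydroxyls to the benzyl ester.

Step 10
Reactants: 14 dibenzyl squarate (3,4-bis(benzyloxy)cyclobut-3-ene-1,2-dione)
Product: 16 3-(benzyloxy)-4-methylcyclobut-3-ene-1,2-dione, via hydroxy adduct 15 (not isolated)
Conditions: MeLi, THF, −78 °C; then conc. HCl (aq.), rt
Reagents that add atoms: methyllithium [Li]C
Why: 1,2-Addition of an organolithium to one of the two equivalent squarate carbonyls, then acid-induced 1,3-transposition: ionisation of the tertiary carbinol, capture of the alkoxy-stabilised cation at the benzyloxy-bearing carbon and loss of benzyl alcohol leave methyl and benzyloxy on the ring double bond.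

Step 11
Reactants: 16 3-(benzyloxy)-4-methylcyclobut-3-ene-1,2-dione
Product: 17 3-(benzyloxy)-4-hydroxy-2-methylcyclobut-2-en-1-one (racemic)
Conditions: LiAlH(Ot-Bu)3, THF, −78 to −40 °C
Reagents that add atoms: none
Why: Chemoselective hydride reduction; the carbonyl attached to the benzyloxy-bearing carbon is a true ketone, whereas the other is a vinylogous ester (BnO–C=C–C=O) and less electrophilic, so the bulky hydride should reduce the former and leave the carbonyl next to the methyl-bearing carbon.

Step 12
Reactants: 17 3-(benzyloxy)-4-hydroxy-2-methylcyclobut-2-en-1-one (racemic)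
Product: 18 3-(benzyloxy)-4-chloro-2-methylcyclobut-2-en-1-one (racemic)
Conditions: PPh3, NCS, CH2Cl2, −20 to 0 °C; used without heating
Reagents that add atoms: N-chlorosuccinimide O=C1CCC(=O)N1Cl
Why: Appel-type deoxychlorination under neutral conditions; chloride displaces the oxyphosphonium of the allylic, α-keto alcohol at C4, and the absence of protic acid avoids loss of benzyl alcohol from the vinylogous ester.

Step 13
Reactants: 12 tributyl{5-[(2S)-7-(benzyloxy)-5-methoxy-2-phenylchroman-8-yl]furan-2-yl}stannane; 18 3-(benzyloxy)-4-chloro-2-methylcyclobut-2-en-1-one (racemic)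
Product: 21 6-(benzyloxy)-2-[(2S)-7-(benzyloxy)-5-methoxy-2-phenylchroman-8-yl]-5-methylbenzofuran-4-ol, via furylcyclobutenone 19 (not isolated), via dienylketene 20 (not isolated)
Conditions: Pd2(dba)3 (cat.), tri(2-furyl)phosphine, dioxane, 50 °C; then 100 °C
Reagents that add atoms: none
Why: Zerovalent palladium inserts into the allylic, α-keto C4–Cl bond of 18, the furyl group of 12 is transferred from tin in preference to butyl, and reductive elimination forms C7'–C7a' to give 19 as a mixture of C4 epimers (Stille coupling). On warming, the strained ring of 19 opens by a thermal conrotatory 4π process to dienylketene 20, whose third double bond is the furan C3a'=C7a' bond. A thermal disrotatory 6π electrocyclisation between the ketene carbon and the furan β-carbon then closes the six-membered benzo ring (C3a'–C4'), and a proton shift aromatises it to phenol 21. The closest known reaction type is the palladium-catalysed coupling of 4-chlorocyclobutenones with aryl- and heteroarylstannanes followed by thermal ring expansion to phenols, a benzannulation that also serves stannylated five-membered heteroarenes. No stereocentre is formed: C4 of 18 and 19 becomes the aromatic C7'–H carbon, so racemic 18 suffices, and C2 of the flavan is remote from every bond change. Site selectivity at the furan is fixed by tin (ipso coupling) and by the fact that only one β-carbon neighbours the new bond; the placement of hydroxyl, methyl and benzyloxy at C4', C5' and C6' is inherited from 18. Only the ketene isomer with the furyl group cis to the ketenyl carbon can close; ring opening is reversible, so the other isomer returns through 19 and is drained by the irreversible aromatisation. The neutral, base-free conditions should leave both benzyl ethers and the C2–O1 benzylic ether untouched.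

Step 14
Reactants: 21 6-(benzyloxy)-2-[(2S)-7-(benzyloxy)-5-methoxy-2-phenylchroman-8-yl]-5-methylbenzofuran-4-ol
Product: 22 6-(benzyloxy)-2-[(2S)-7-(benzyloxy)-5-methoxy-2-phenylchroman-8-yl]-4-methoxy-5-methylbenzofuran
Conditions: MeI, K2CO3, DMF, rt
Reagents that add atoms: methyl iodide CI
Why: Williamson methylation of the only free phenol; carbonate deprotonates the C4' hydroxyl and methyl iodide alkylates it, while every other oxygen is already an ether.

Step 15
Reactants: 22 6-(benzyloxy)-2-[(2S)-7-(benzyloxy)-5-methoxy-2-phenylchroman-8-yl]-4-methoxy-5-methylbenzofuran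
Product: 23 (2S)-8-(6-hydroxy-4-methoxy-5-methylbenzofuran-2-yl)-5-methoxy-2-phenylchroman-7-ol
Conditions: H2 (1 atm), Pd/C, EtOAc/MeOH, rt
Reagents that add atoms: none
Why: Catalytic hydrogenolysis of two aryl benzyl ethers at ambient pressure; the cyclic C2–O1 benzylic ether of a 2-arylchroman and the benzofuran C2'=C3' bond react much more slowly, so the reaction is stopped once both benzyl groups are gone and C2 stays untouched.

## Compound list

1 | 2,4-dihydroxy-6-methoxybenzaldehyde | COc1cc(O)cc(O)c1C=O | starting material
2 | 4-(benzyloxy)-2-hydroxy-6-methoxybenzaldehyde | COc1cc(OCc2ccccc2)cc(O)c1C=O | intermediate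
3 | acetophenone | CC(=O)c1ccccc1 | starting material
4 | (E)-3-[4-(benzyloxy)-2-hydroxy-6-methoxyphenyl]-1-phenylprop-2-en-1-one | COc1cc(OCc2ccccc2)cc(O)c1/C=C/C(=O)c1ccccc1 | intermediate
5 | 3-[4-(benzyloxy)-2-hydroxy-6-methoxyphenyl]-1-phenylpropan-1-one | COc1cc(OCc2ccccc2)cc(O)c1CCC(=O)c1ccccc1 | intermediate
6 | 5-(benzyloxy)-2-[(3R)-3-hydroxy-3-phenylpropyl]-3-methoxyphenol | COc1cc(OCc2ccccc2)cc(O)c1CC[C@@H](O)c1ccccc1 | intermediate
7 | (2S)-7-(benzyloxy)-5-methoxy-2-phenylchroman | COc1cc(OCc2ccccc2)cc2c1CC[C@@H](c1ccccc1)O2 | intermediate
8 | (2S)-7-(benzyloxy)-8-bromo-5-methoxy-2-phenylchroman | COc1cc(OCc2ccccc2)c(Br)c2c1CC[C@@H](c1ccccc1)O2 | intermediate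
9 | furan-2-ylboronic acid | OB(O)c1ccco1 | starting material
10 | 2-[(2S)-7-(benzyloxy)-5-methoxy-2-phenylchroman-8-yl]furan | COc1cc(OCc2ccccc2)c(-c2ccco2)c2c1CC[C@@H](c1ccccc1)O2 | intermediate
11 | {5-[(2S)-7-(benzyloxy)-5-methoxy-2-phenylchroman-8-yl]furan-2-yl}lithium | COc1cc(OCc2ccccc2)c(-c2ccc([Li])o2)c2c1CC[C@@H](c1ccccc1)O2 | intermediate
12 | tributyl{5-[(2S)-7-(benzyloxy)-5-methoxy-2-phenylchroman-8-yl]furan-2-yl}stannane | COc1cc(OCc2ccccc2)c(-c2ccc([Sn](CCCC)(CCCC)CCCC)o2)c2c1CC[C@@H](c1ccccc1)O2 | intermediate
13 | squaric acid (3,4-dihydroxycyclobut-3-ene-1,2-dione) | OC1=C(O)C(=O)C1=O | starting material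
14 | dibenzyl squarate (3,4-bis(benzyloxy)cyclobut-3-ene-1,2-dione) | O=C1C(=O)C(OCc2ccccc2)=C1OCc1ccccc1 | intermediate
15 | 2,3-bis(benzyloxy)-4-hydroxy-4-methylcyclobut-2-en-1-one (racemic) | CC1(O)C(OCc2ccccc2)=C(OCc2ccccc2)C1=O | intermediate
16 | 3-(benzyloxy)-4-methylcyclobut-3-ene-1,2-dione | CC1=C(OCc2ccccc2)C(=O)C1=O | intermediate
17 | 3-(benzyloxy)-4-hydroxy-2-methylcyclobut-2-en-1-one (racemic) | CC1=C(OCc2ccccc2)C(O)C1=O | intermediate
18 | 3-(benzyloxy)-4-chloro-2-methylcyclobut-2-en-1-one (racemic) | CC1=C(OCc2ccccc2)C(Cl)C1=O | intermediate
19 | 3-(benzyloxy)-4-{5-[(2S)-7-(benzyloxy)-5-methoxy-2-phenylchroman-8-yl]furan-2-yl}-2-methylcyclobut-2-en-1-one (both C4 epimers) | COc1cc(OCc2ccccc2)c(-c2ccc(C3C(=O)C(C)=C3OCc3ccccc3)o2)c2c1CC[C@@H](c1ccccc1)O2 | intermediate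
20 | (3E)-3-(benzyloxy)-4-{5-[(2S)-7-(benzyloxy)-5-methoxy-2-phenylchroman-8-yl]furan-2-yl}-2-methylbuta-1,3-dien-1-one | COc1cc(OCc2ccccc2)c(-c2ccc(/C=C(\C(C)=C=O)OCc3ccccc3)o2)c2c1CC[C@@H](c1ccccc1)O2 | intermediate
21 | 6-(benzyloxy)-2-[(2S)-7-(benzyloxy)-5-methoxy-2-phenylchroman-8-yl]-5-methylbenzofuran-4-ol | COc1cc(OCc2ccccc2)c(-c2cc3c(O)c(C)c(OCc4ccccc4)cc3o2)c2c1CC[C@@H](c1ccccc1)O2 | intermediate
22 | 6-(benzyloxy)-2-[(2S)-7-(benzyloxy)-5-methoxy-2-phenylchroman-8-yl]-4-methoxy-5-methylbenzofuran | COc1cc(OCc2ccccc2)c(-c2cc3c(OC)c(C)c(OCc4ccccc4)cc3o2)c2c1CC[C@@H](c1ccccc1)O2 | intermediate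
23 | (2S)-8-(6-hydroxy-4-methoxy-5-methylbenzofuran-2-yl)-5-methoxy-2-phenylchroman-7-ol | COc1cc(O)c(-c2cc3c(OC)c(C)c(O)cc3o2)c2c1CC[C@@H](c1ccccc1)O2 | target

## Step count and least certain steps

Total: 15 steps. Longest linear sequence: 11 steps (1 to 23 through steps 1 to 8 and 13 to 15); the cyclobutenone branch (steps 9 to 12) has 4 steps.

**Step 13 (key step).** The hindered, electron-rich stannane 12 may transmetalate slowly, so that protodestannylation of 12 or thermal ring opening of chloride 18 before coupling takes over, and the flavan unit must survive the heating. The fallback makes the biaryl bond last; it sets out from chloride 18 and bromide 8 and comes back at 22. Chloride 18 is coupled under the conditions of step 13 with tributyl(furan-2-yl)stannane, the simplest stannane of this class. This should give 3-(benzyloxy)-4-(furan-2-yl)-2-methylcyclobut-2-en-1-one F1 and, on heating, 6-(benzyloxy)-5-methylbenzofuran-4-ol F2. O-Methylation (MeI, K2CO3) gives 6-(benzyloxy)-4-methoxy-5-methylbenzofuran F3. Deprotonation at C2' with n-BuLi and trapping with 2-isopropoxy-4,4,5,5-tetramethyl-1,3,2-dioxaborolane gives 2-[6-(benzyloxy)-4-methoxy-5-methylbenzofuran-2-yl]-4,4,5,5-tetramethyl-1,3,2-dioxaborolane F4. Suzuki–Miyaura coupling of F4 with 8 (Pd(OAc)2, SPhos, K3PO4) then gives 22.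

**Step 12.** Adventitious acid may make 17 lose benzyl alcohol and collapse to a cyclobutenedione, chloride may be delivered with allylic transposition, and 18 may ring-open on concentration. The fallback separates activation from displacement; it sets out from 17 and comes back at 18. Alcohol 17 is converted with MsCl and Et3N at −40 °C into 2-(benzyloxy)-3-methyl-4-oxocyclobut-2-en-1-yl methanesulfonate F5, which is displaced with LiCl in THF at 0 °C under buffered, acid-free conditions, and 18 is used as a cold solution.

**Step 6.** Bromination may occur at C6 as well as C8, or twice, because both positions are strongly activated. The fallback lets the free phenol direct the halogen before ring closure; it sets out from 6 and comes back at 8. Amine-catalysed ortho-bromination of 6 (NBS, catalytic i-Pr2NH, CH2Cl2, low temperature) should give 3-(benzyloxy)-2-bromo-6-[(3R)-3-hydroxy-3-phenylpropyl]-5-methoxyphenol F6, and Mitsunobu closure of F6 (PPh3, DIAD, THF) as in step 5 then gives 8.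

**Step 5.** Partial ionisation of the activated benzylic alcohol would erode the enantiomeric purity, and elimination to a styrene is a competing pathway. The fallback sets the stereocentre by hydrogenation instead of substitution; it sets out from 5 and comes back at 7. Acid-catalysed cyclodehydration of 5 (TsOH, toluene, water removal) gives 7-(benzyloxy)-5-methoxy-2-phenyl-4H-chromene F7. Asymmetric hydrogenation of the enol ether double bond of F7 with [Ir(cod)(tBu-PHOX)]BArF, the ligand enantiomer being chosen for (2S), then gives 7 without touching the benzyl ether.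

**Step 8.** Competing deprotonation at the benzylic CH2 of the benzyl ether or at C6–H, or incomplete lithiation, would lower the purity of 12. The fallback installs furan and tin in one coupling; it sets out from 8 and comes back at 12. Stille coupling of 8 with an excess of 2,5-bis(tributylstannyl)furan (Pd(PPh3)4, toluene, 100 °C) gives 12 directly. No new compound is made on this way, hence the entry F0.

## Further compounds

F1 | step 13 | 3-(benzyloxy)-4-(furan-2-yl)-2-methylcyclobut-2-en-1-one (racemic) | CC1=C(OCc2ccccc2)C(c2ccco2)C1=O
F2 | step 13 | 6-(benzyloxy)-5-methylbenzofuran-4-ol | Cc1c(O)c2ccoc2cc1OCc1ccccc1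
F3 | step 13 | 6-(benzyloxy)-4-methoxy-5-methylbenzofuran | COc1c(C)c(OCc2ccccc2)cc2occc12
F4 | step 13 | 2-[6-(benzyloxy)-4-methoxy-5-methylbenzofuran-2-yl]-4,4,5,5-tetramethyl-1,3,2-dioxaborolane | COc1c(C)c(OCc2ccccc2)cc2oc(B3OC(C)(C)C(C)(C)O3)cc12
F5 | step 12 | 2-(benzyloxy)-3-methyl-4-oxocyclobut-2-en-1-yl methanesulfonate (racemic) | CC1=C(OCc2ccccc2)C(OS(C)(=O)=O)C1=O
F6 | step 6 | 3-(benzyloxy)-2-bromo-6-[(3R)-3-hydroxy-3-phenylpropyl]-5-methoxyphenol | COc1cc(OCc2ccccc2)c(Br)c(O)c1CC[C@@H](O)c1ccccc1
F7 | step 5 | 7-(benzyloxy)-5-methoxy-2-phenyl-4H-chromene | COc1cc(OCc2ccccc2)cc2c1CC=C(c1ccccc1)O2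
F0 | step 8 | none | none
A1 | alternative 1 | 2-[(3R)-3-(tert-butyldimethylsilyloxy)-3-phenylpropyl]-3-methoxy-6-[4-methoxy-5-methyl-6-(triisopropylsilyloxy)benzofuran-2-yl]-5-(triisopropylsilyloxy)phenol | COc1cc(O[Si](C(C)C)(C(C)C)C(C)C)c(-c2cc3c(OC)c(C)c(O[Si](C(C)C)(C(C)C)C(C)C)cc3o2)c(O)c1CC[C@H](c1ccccc1)O[Si](C)(C)C(C)(C)C
A2 | alternative 1 | (7R)-7-(tert-butyldimethylsilyloxy)-1-diazo-3-methoxy-7-phenylhept-3-en-2-one | [N-]=[N+]=CC(=O)C(OC)=CCC[C@H](c1ccccc1)O[Si](C)(C)C(C)(C)C
A3 | alternative 1 | triisopropyl({[4-methoxy-5-methyl-6-(triisopropylsilyloxy)benzofuran-2-yl]ethynyl}oxy)silane | COc1c(C)c(O[Si](C(C)C)(C(C)C)C(C)C)cc2oc(C#CO[Si](C(C)C)(C(C)C)C(C)C)cc12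
A4 | alternative 2 | 1-[(2S)-7-hydroxy-5-methoxy-2-phenylchroman-8-yl]ethan-1-one | COc1cc(O)c(C(C)=O)c2c1CC[C@@H](c1ccccc1)O2
A5 | alternative 2 | 1-[2,6-dihydroxy-3-(hydroxymethyl)-4-methoxyphenyl]ethan-1-one | COc1cc(O)c(C(C)=O)c(O)c1CO
A6 | alternative 2 | styrene | C=Cc1ccccc1
A7 | alternative 2 | scandium tris(trifluoromethanesulfonate) | [Sc+3].[O-]S(=O)(=O)C(F)(F)F.[O-]S(=O)(=O)C(F)(F)F.[O-]S(=O)(=O)C(F)(F)F
A8 | alternative 3 | (2S)-7-(benzyloxy)-5-methoxy-8-[4-methoxy-5-methyl-6-(triisopropylsilyloxy)benzofuran-2-yl]-2-phenylchroman | COc1cc(OCc2ccccc2)c(-c2cc3c(OC)c(C)c(O[Si](C(C)C)(C(C)C)C(C)C)cc3o2)c2c1CC[C@@H](c1ccccc1)O2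
A9 | alternative 3 | {2-[(2S)-7-(benzyloxy)-5-methoxy-2-phenylchroman-8-carbonyloxy]-6-methoxy-5-methyl-4-(triisopropylsilyloxy)benzyl}triphenylphosphonium bromide | COc1cc(OCc2ccccc2)c(C(=O)Oc2cc(O[Si](C(C)C)(C(C)C)C(C)C)c(C)c(OC)c2C[P+](c2ccccc2)(c2ccccc2)c2ccccc2)c2c1CC[C@@H](c1ccccc1)O2.[Br-]
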